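**Plan**
Retrosynthesis: the two aryl O–CH3 bonds and the aryl pivalate C–O bond are cut last. Ring A, the central ring numbered C1(OH), C2(H), C3(OH), C4(benzyl), C5(phenethyl), C6(benzyl), is then opened at C1–C2 and C1–C6, which releases C1 as carbon monoxide.
Enabling feature: C2 carries only hydrogen and lies between the two oxygen-bearing carbons, so C2–C3 can be a terminal alkyne, C1 a carbonyl carbon, and the C3 oxygen can arrive by a 1,2-acyloxy shift from C4, while C4–C6 carry all three carbon substituents on an open chain.
The resulting 3-pivaloyloxy-1,4-enyne is cut at the ester C–O bond, at C3–C4 (ethynyl addition to a ketone), at C5=C6 (Horner–Wadsworth–Emmons olefination) and at C4–C5 (acylation of a phosphonate carbanion).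
Forward: phosphonate, then β-ketophosphonate, E-enone, ethynyl carbinol, pivalate, ring A by [5+1] closure with CO, and deprotection; ring A is the only ring formed, and the three outer benzene rings are bought.
Stereochemistry: the target is achiral; the E alkene geometry comes from the olefination, and the racemic carbinol centre disappears when ring A aromatises.

Key step: step 6

Remark: no configuration has to be set; the stereocentres of 5, 9, 10, 11 and 13 are racemic and are lost before the end.

**Step 1**
Reactants: 1 (3-bromopropyl)benzene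
Product: 2 diethyl (3-phenylpropyl)phosphonate
Conditions: P(OEt)3 (3 equiv), neat, 150 °C, EtBr distilled off
Reagents that add atoms: triethyl phosphite, CCOP(OCC)OCC
Why: Michaelis–Arbuzov reaction, in which the unhindered primary bromide alkylates phosphorus and bromide then dealkylates the phosphonium salt.

**Step 2**
Reactants: 2 diethyl (3-phenylpropyl)phosphonate; 3 methyl 2-(4-methoxyphenyl)acetate
Product: 5 diethyl [1-(4-methoxyphenyl)-2-oxo-5-phenylpentan-3-yl]phosphonate (racemic), via lithiated phosphonate 4 (not isolated)
Conditions: 2 (2.2 equiv), n-BuLi (2.1 equiv), THF, −78 °C; then 3 (1.0 equiv), −78 → −20 °C; aq. NH4Cl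
Reagents that add atoms: none
Why: Claisen-type acylation of an α-lithiated phosphonate by an ester, run with a second equivalent of the carbanion so that the more acidic β-ketophosphonate is stored as its enolate; at −78 °C acyl substitution on the arylacetate should outrun proton transfer, as it does with unbranched lithiated phosphonates.

**Step 3**
Reactants: 5 diethyl [1-(4-methoxyphenyl)-2-oxo-5-phenylpentan-3-yl]phosphonate; 6 2-(4-methoxyphenyl)acetaldehyde
Product: 7 (E)-1,5-bis(4-methoxyphenyl)-3-(2-phenylethyl)pent-3-en-2-one
Conditions: Ba(OH)2 (0.8 equiv), THF, rt; then 6 (1.3 equiv, freshly distilled), THF/H2O 40:1, 0 °C → rt; aq. NH4Cl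
Reagents that add atoms: none
Why: Horner–Wadsworth–Emmons olefination of a β-ketophosphonate under mild Ba(OH)2 conditions that tolerate enolisable aldehydes; reversible addition and syn-elimination of phosphate should place the acyl group trans to the new 4-methoxybenzyl group, giving the E alkene.

**Step 4**
Reactants: 7 (E)-1,5-bis(4-methoxyphenyl)-3-(2-phenylethyl)pent-3-en-2-one; 8 ethynylmagnesium bromide
Product: 9 racemic (E)-3-(4-methoxybenzyl)-6-(4-methoxyphenyl)-4-(2-phenylethyl)hex-4-en-1-yn-3-ol
Conditions: CeCl3 (anhydrous, 2 equiv), HC≡CMgBr (3 equiv), THF, −78 → 0 °C; aq. NH4Cl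
Reagents that add atoms: none
Why: 1,2-addition of an alkynyl organometallic to an enone, with transmetalation to the less basic organocerium reagent to suppress enolisation of the benzylic ketone; the new carbinol centre forms racemic, which does not matter because it becomes the sp2 ring carbon C4 in step 6.

**Step 5**
Reactants: 9 racemic (E)-3-(4-methoxybenzyl)-6-(4-methoxyphenyl)-4-(2-phenylethyl)hex-4-en-1-yn-3-ol
Product: 11 racemic (E)-3-(4-methoxybenzyl)-6-(4-methoxyphenyl)-4-(2-phenylethyl)hex-4-en-1-yn-3-yl pivalate, via lithium alkoxide 10 (not isolated)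
Conditions: LiN(SiMe3)2 (1.05 equiv), THF, −78 °C; then t-BuCOCl (1.5 equiv), −78 °C → rt
Reagents that add atoms: pivaloyl chloride, CC(C)(C)C(=O)Cl
Why: O-acylation of a pre-formed lithium alkoxide with an acid chloride, the usual esterification of hindered tertiary propargylic alcohols; one equivalent of amide base removes only the hydroxyl proton and leaves the less acidic alkyne C–H untouched.

**Step 6**
Reactants: 11 racemic (E)-3-(4-methoxybenzyl)-6-(4-methoxyphenyl)-4-(2-phenylethyl)hex-4-en-1-yn-3-yl pivalate; 12 carbon monoxide
Product: 14 5-hydroxy-2,4-bis(4-methoxybenzyl)-3-(2-phenylethyl)phenyl pivalate, via cyclohexadienone tautomer 13 (not isolated)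
Conditions: [Rh(CO)2Cl]2 (5 mol %), CO (80 atm), CH2Cl2, 80 °C, autoclave
Reagents that add atoms: none
Why: This is the known rhodium-catalysed carbonylative [5+1] benzannulation of 3-acyloxy-1,4-enynes, which gives resorcinol monoesters. Coordination of monovalent rhodium to the terminal alkyne induces a 1,2-shift of the pivaloyloxy group from the carbinol carbon to the internal alkyne carbon (future C3), leaving a rhodium vinylcarbene at the former alkyne CH (future C2) in conjugation with the trisubstituted alkene. Metalla-6π-electrocyclisation to a rhodacyclohexadiene, CO insertion and reductive elimination form C1–C2 and C1–C6, so ring A closes as a six-membered carbocycle from five enyne carbons and one CO carbon, first as dienone 13 and then, by enolisation, as the phenol. No stereocentre is formed, and the racemic carbinol centre of 11 becomes the sp2 carbon C4. The step needs 1,2- rather than 1,3-acyloxy migration, which the unsubstituted alkyne terminus and the electron-rich pivalate favour, and carbonylation rather than direct five-membered ring closure, which the high CO pressure favours. The E alkene places hydrogen, not the 4-methoxybenzyl group, on the inner side of the alkene terminus, so that C6 can reach the metal.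

**Step 7**
Reactants: 14 5-hydroxy-2,4-bis(4-methoxybenzyl)-3-(2-phenylethyl)phenyl pivalate
Product: 15 4,6-bis(4-methoxybenzyl)-5-(2-phenylethyl)benzene-1,3-diol
Conditions: NaOMe (3 equiv), MeOH (degassed), 50 °C, argon; aq. NH4Cl
Reagents that add atoms: none
Why: Base-mediated transesterification (methanolysis) of an aryl ester, in which the phenoxide is a good leaving group and the aryl methyl ethers are inert to methoxide at this temperature.

**Step 8**
Reactants: 15 4,6-bis(4-methoxybenzyl)-5-(2-phenylethyl)benzene-1,3-diol
Product: 16 4,6-bis(4-hydroxybenzyl)-5-(2-phenylethyl)benzene-1,3-diol (target)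
Conditions: BBr3 (6 equiv), CH2Cl2, −78 → 0 °C; then H2O, 0 °C
Reagents that add atoms: none
Why: Lewis-acid O-demethylation of aryl methyl ethers with BBr3 (boron–ether adduct, then attack of bromide on methyl), with the free phenols held as aryloxyboron species until hydrolysis and the temperature kept at or below 0 °C to avoid acid-induced migration of the benzyl groups.

**Compound list**
1 | (3-bromopropyl)benzene | BrCCCc1ccccc1 | starting material
2 | diethyl (3-phenylpropyl)phosphonate | CCOP(=O)(OCC)CCCc1ccccc1 | intermediate
3 | methyl 2-(4-methoxyphenyl)acetate | COC(=O)Cc1ccc(OC)cc1 | starting material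
4 | diethyl (1-lithio-3-phenylpropyl)phosphonate | [Li]C(CCc1ccccc1)P(=O)(OCC)OCC | intermediate (not isolated)
5 | diethyl [1-(4-methoxyphenyl)-2-oxo-5-phenylpentan-3-yl]phosphonate (racemic) | CCOP(=O)(OCC)C(CCc1ccccc1)C(=O)Cc1ccc(OC)cc1 | intermediate
6 | 2-(4-methoxyphenyl)acetaldehyde | COc1ccc(CC=O)cc1 | starting material
7 | (E)-1,5-bis(4-methoxyphenyl)-3-(2-phenylethyl)pent-3-en-2-one | COc1ccc(CC(=O)/C(CCc2ccccc2)=C/Cc2ccc(OC)cc2)cc1 | intermediate
8 | ethynylmagnesium bromide | C#C[Mg]Br | starting material
9 | racemic (E)-3-(4-methoxybenzyl)-6-(4-methoxyphenyl)-4-(2-phenylethyl)hex-4-en-1-yn-3-ol | C#CC(O)(Cc1ccc(OC)cc1)/C(CCc1ccccc1)=C/Cc1ccc(OC)cc1 | intermediate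
10 | lithium (E)-3-(4-methoxybenzyl)-6-(4-methoxyphenyl)-4-(2-phenylethyl)hex-4-en-1-yn-3-olate (racemic) | [Li]OC(C#C)(Cc1ccc(OC)cc1)/C(CCc1ccccc1)=C/Cc1ccc(OC)cc1 | intermediate (not isolated)
11 | racemic (E)-3-(4-methoxybenzyl)-6-(4-methoxyphenyl)-4-(2-phenylethyl)hex-4-en-1-yn-3-yl pivalate | C#CC(Cc1ccc(OC)cc1)(OC(=O)C(C)(C)C)/C(CCc1ccccc1)=C/Cc1ccc(OC)cc1 | intermediate
12 | carbon monoxide | [C-]#[O+] | starting material
13 | racemic 4,6-bis(4-methoxybenzyl)-3-oxo-5-(2-phenylethyl)cyclohexa-1,5-dien-1-yl pivalate (keto tautomer of 14) | O=C1C=C(OC(=O)C(C)(C)C)C(Cc2ccc(OC)cc2)=C(CCc2ccccc2)C1Cc1ccc(OC)cc1 | intermediate (not isolated)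
14 | 5-hydroxy-2,4-bis(4-methoxybenzyl)-3-(2-phenylethyl)phenyl pivalate | COc1ccc(Cc2c(O)cc(OC(=O)C(C)(C)C)c(Cc3ccc(OC)cc3)c2CCc2ccccc2)cc1 | intermediate
15 | 4,6-bis(4-methoxybenzyl)-5-(2-phenylethyl)benzene-1,3-diol | COc1ccc(Cc2c(O)cc(O)c(Cc3ccc(OC)cc3)c2CCc2ccccc2)cc1 | intermediate
16 | 4,6-bis(4-hydroxybenzyl)-5-(2-phenylethyl)benzene-1,3-diol | Oc1ccc(Cc2c(O)cc(O)c(Cc3ccc(O)cc3)c2CCc2ccccc2)cc1 | target

**Step count and risks**
Total: 8 steps. Longest linear sequence: 8 steps, from 1 to 16.

Step 6 (carbonylative benzannulation). The 1,2-acyloxy shift of the crowded tertiary pivalate may be slow. Ionisation of the doubly activated propargylic–allylic C–O bond with elimination, or a 1,3-shift to an allenyl ester, could then outrun carbonylation. The fallback changes the migrating group; it sets out from 9 and comes back at 15. Alcohol 9 would be acylated through lithium alkoxide 10 with 4-(dimethylamino)benzoyl chloride to racemic (E)-3-(4-methoxybenzyl)-6-(4-methoxyphenyl)-4-(2-phenylethyl)hex-4-en-1-yn-3-yl 4-(dimethylamino)benzoate F1. Its electron-rich aroyloxy group is known to migrate faster under rhodium catalysis, so the same [Rh(CO)2Cl]2/CO benzannulation could be run at lower temperature. It should pass through racemic 4,6-bis(4-methoxybenzyl)-3-oxo-5-(2-phenylethyl)cyclohexa-1,5-dien-1-yl 4-(dimethylamino)benzoate F2 to 5-hydroxy-2,4-bis(4-methoxybenzyl)-3-(2-phenylethyl)phenyl 4-(dimethylamino)benzoate F3. Methanolysis of F3 with NaOMe in MeOH would then give 15.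

Step 3 (olefination). The enolisable arylacetaldehyde may self-condense under base, and the new double bond may migrate out of conjugation with the ketone into conjugation with the anisyl ring; E selectivity may also be eroded. The fallback avoids both the aldehyde and the basic medium; it sets out from 5 and comes back at 7. β-Ketophosphonate 5 would be olefinated with aqueous formaldehyde (K2CO3, THF/H2O, rt) to 1-(4-methoxyphenyl)-3-methylidene-5-phenylpentan-2-one F4. Cross-metathesis of F4 with commercial 4-allylanisole (second-generation Hoveyda–Grubbs catalyst, 1,4-benzoquinone, CH2Cl2, 40 °C) should then give the thermodynamically preferred E-enone 7 with loss of ethene.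

Step 2 (acylation). Proton transfer from the acidic benzylic position of the ester to the branched lithiated phosphonate may compete with acyl substitution and return both partners. The fallback changes the oxidation level of the electrophile; it sets out from 2 and comes back at 5. Lithiated phosphonate 4, made from 2 as before, would be added at −78 °C to aldehyde 6, where carbonyl addition is much faster than enolisation. This should give diethyl [2-hydroxy-1-(4-methoxyphenyl)-5-phenylpentan-3-yl]phosphonate F5 as a mixture of racemic diastereomers. Oxidation of F5 with Dess–Martin periodinane (NaHCO3, CH2Cl2, rt) would give 5.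

**Further compounds**
F1 | step 6 | racemic (E)-3-(4-methoxybenzyl)-6-(4-methoxyphenyl)-4-(2-phenylethyl)hex-4-en-1-yn-3-yl 4-(dimethylamino)benzoate | C#CC(Cc1ccc(OC)cc1)(OC(=O)c1ccc(N(C)C)cc1)/C(CCc1ccccc1)=C/Cc1ccc(OC)cc1
F2 | step 6 | racemic 4,6-bis(4-methoxybenzyl)-3-oxo-5-(2-phenylethyl)cyclohexa-1,5-dien-1-yl 4-(dimethylamino)benzoate | O=C1C=C(OC(=O)c2ccc(N(C)C)cc2)C(Cc2ccc(OC)cc2)=C(CCc2ccccc2)C1Cc1ccc(OC)cc1
F3 | step 6 | 5-hydroxy-2,4-bis(4-methoxybenzyl)-3-(2-phenylethyl)phenyl 4-(dimethylamino)benzoate | COc1ccc(Cc2c(O)cc(OC(=O)c3ccc(N(C)C)cc3)c(Cc3ccc(OC)cc3)c2CCc2ccccc2)cc1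
F4 | step 3 | 1-(4-methoxyphenyl)-3-methylidene-5-phenylpentan-2-one | C=C(CCc1ccccc1)C(=O)Cc1ccc(OC)cc1
F5 | step 2 | diethyl [2-hydroxy-1-(4-methoxyphenyl)-5-phenylpentan-3-yl]phosphonate (mixture of racemic diastereomers) | CCOP(=O)(OCC)C(CCc1ccccc1)C(O)Cc1ccc(OC)cc1
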